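(Its constants are assumed; the flask was simulated.)

I decide to reckon this flask as one equilibrium, which is the cheapest route, and to use the rates for one job: checking that the run gets there in time.

substrate 20 mM; reagent 0.700 equiv; time 20 h

    substrate + reagent ⇌ target (K1 = 85.3 M⁻¹, k1 = 0.417 M⁻¹ min⁻¹)
    target ⇌ isomer of the product (K2 = 1.5, k2 = 0.0421 min⁻¹)

- why nothing more happens at 20 h, or that something still does (it is still moving / the reagent has run out first / all of the substrate has reacted / forward and back rates have come level)
- part of the substrate gone at 20 h
- the target standing at 20 h, as a percentage of the substrate charged

- the reaction counts as stopped when no species that holds the substrate changes by six tenths of a point or more over the second half of the time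
- run time (flask): 20 h

I climb a ladder of half-lives. On the fastest rung, target and isomer of the product relax into each other with a half-life of 0.165 h, both ways counted. This is shorter than the 2.0 h the substrate needs by the forward rate of the first step at the charged reagent, and much shorter than the run of 20 h, so I expect the pair to stand at its equilibrium ratio by the end of the run. At that ratio target holds 40.0% of what has reacted, below the even split of a symmetric pair. On the next rung, the run lasts ten times that forward half-life, so I expect forward and back rates to have come level by the end: thermodynamic control.

For the end state the pair acts as one product. I carry the lumped binding number G, the constant of the first step times one plus the constant of the second, times the charged substrate: 4.26. With amounts in units of the substrate charge, the converted part x over the product of substrate left and reagent left equals G. This gives x = 48.2% and target 19.3%.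

The forecast says forward and back rates have come level, with 48.2% gone and 19.3% of target, on the grounds that “20 h is ample for both equilibria to settle”.

The simulation gives forward and back rates have come level, 48.2% and 19.3%. The neighbouring flask takes 1.80 equiv of reagent on the same substrate, so G stays 4.26 and the equivalents change. My x becomes 80.9%, and target, at 40.0% of that, 32.4%. Simulated, that neighbouring flask shows 80.9% gone and target at 32.3%, with the isomer of the product beside it at 48.5%.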